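**Retrosynthetic overview**

1. The C6 side chain goes on last: catalyst-controlled Michael addition of the ring-A vinylogous acid 18 to cinnamaldehyde, then aldehyde to acid.
2. Ring A is closed second, by Dieckmann condensation (C5–C6) of keto ester 17.
3. Ring B is made first: a three-component Maitland–Japp annulation of dienol ether 11, acetaldehyde and aldehyde 8 forms C2–C3 and C4a–C8a (and O1–C8a) in one flask; a selenoxide dehydrogenation then restores C4a=C8a.
4. Enabling feature: ring B is a 2,3-dihydro-4H-pyran-4-one whose C4a lies between the C4 ketone and the C5 carbonyl of ring A, and whose C8a is the O1-bearing β-carbon. O1–C2–C3–C4(=O)–C4a is therefore a δ-hydroxy-β-keto ester, and C8a is an aldehyde carbon one oxidation level down.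
5. The quaternary C8 comes from the chiral pool: double Fráter–Seebach alkylation of methyl (S)-3-hydroxybutanoate, first with a lavandulyl electrophile from (R)-lavandulol, then with prenyl bromide.

Key step: step 8

Remark: (R)-lavandulol and methyl (S)-3-hydroxybutanoate are taken as commercial chiral-pool materials; the core is numbered as a chromanone (O1, C2, C3, C4, C4a, C5 to C8, C8a), ring A being the carbocycle and ring B the pyranone; "lavandulyl" means 5-methyl-2-(prop-1-en-2-yl)hex-4-en-1-yl and "prenyl" means 3-methylbut-2-en-1-yl.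

**Route**

Step 1
Reactants: 1 (R)-lavandulol
Product: 2 (R)-lavandulyl trifluoromethanesulfonate
Conditions: Tf2O, 2,6-lutidine, CH2Cl2, −78 °C; cold work-up, used at once
Reagents that add atoms: trifluoromethanesulfonic anhydride O=S(=O)(OS(=O)(=O)C(F)(F)F)C(F)(F)F
Why: O-sulfonylation of a primary alcohol gives an electrophile reactive enough for SN2 at −78 °C; the stereocentre is not touched.

Step 2
Reactants: 3 methyl (S)-3-hydroxybutanoate; 2 (R)-lavandulyl trifluoromethanesulfonate
Product: 4 methyl (2S,3S)-3-hydroxy-2-[(2S)-lavandulyl]butanoate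
Conditions: LiN(iPr)2 (2.2 equiv), THF, −78 → −20 °C; then 2, DMPU, −78 → −40 °C
Reagents that add atoms: none
Why: Fráter–Seebach alkylation, in which the lithium-chelated dianion is alkylated on the face anti to the C3 methyl group and should give the anti (2S,3S) product.

Step 3
Reactants: 4 methyl (2S,3S)-3-hydroxy-2-[(2S)-lavandulyl]butanoate; 5 prenyl bromide
Product: 6 methyl (2R,3S)-3-hydroxy-2-[(2S)-lavandulyl]-2-prenylbutanoate
Conditions: LiN(iPr)2 (2.5 equiv), THF/DMPU, −78 → −10 °C; then 5, −78 → −20 °C
Reagents that add atoms: none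
Why: Second Fráter–Seebach alkylation, in which prenyl bromide again enters anti to the C3 methyl group of the re-formed chelated dianion, so the order lavandulyl-then-prenyl should fix the quaternary centre in the configuration the target needs.

Step 4
Reactants: 6 methyl (2R,3S)-3-hydroxy-2-[(2S)-lavandulyl]-2-prenylbutanoate
Product: 7 (2S,3S)-2-[(2S)-lavandulyl]-2-prenylbutane-1,3-diol
Conditions: LiAlH4, THF, 0 °C → rt
Reagents that add atoms: none
Why: Hydride reduction of the hindered ester to the primary alcohol; alkenes and stereocentres are untouched.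

Step 5
Reactants: 7 (2S,3S)-2-[(2S)-lavandulyl]-2-prenylbutane-1,3-diol
Product: 8 (2S)-2-acetyl-2-[(2S)-lavandulyl]-5-methylhex-4-enal
Conditions: Dess–Martin periodinane (2.5 equiv), NaHCO3, CH2Cl2, 0 °C → rt; used without storage
Reagents that add atoms: none
Why: Dess–Martin oxidation of both alcohols under neutral conditions; the quaternary centre cannot epimerise and the controlling carbinol centre is deliberately destroyed.

Step 6
Reactants: 9 methyl 3-oxopentanoate
Product: 10 methyl 3-(trimethylsilyloxy)pent-2-enoate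
Conditions: Me3SiCl, Et3N, hexane, rt
Reagents that add atoms: chlorotrimethylsilane C[Si](C)(C)Cl
Why: O-silylation of the β-keto ester enol (silyl enol ether formation).

Step 7
Reactants: 10 methyl 3-(trimethylsilyloxy)pent-2-enoate
Product: 11 1-methoxy-1,3-bis(trimethylsilyloxy)penta-1,3-diene
Conditions: LiN(iPr)2, THF, −78 °C; then Me3SiCl, −78 °C → rt
Reagents that add atoms: chlorotrimethylsilane C[Si](C)(C)Cl
Why: γ-Deprotonation of the vinylogous ester and O-silylation, the standard preparation of 1,3-bis(silyloxy)dienes from β-keto esters.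

Step 8
Reactants: 11 1-methoxy-1,3-bis(trimethylsilyloxy)penta-1,3-diene; 12 acetaldehyde; 8 (2S)-2-acetyl-2-[(2S)-lavandulyl]-5-methylhex-4-enal
Product: 15 2,6-cis-tetrahydropyranone ester (enol form), via hydroxy keto ester 13 (not isolated), via Knoevenagel adduct 14 (not isolated)
Conditions: Ti(OiPr)4/(S)-BINOL (10 mol% each), 4 Å MS, THF, −78 → −20 °C; then MeOH, CF3CO2H (cat.), 0 °C; then 8, piperidine/AcOH (20 mol%), 4 Å MS, rt
Reagents that add atoms: none
Why: The complex formed from Ti(OiPr)4 and (S)-BINOL activates acetaldehyde and the terminal carbon of dienol ether 11 adds in a vinylogous Mukaiyama aldol reaction to make C2–C3; after desilylation the active methylene C4a of 13 condenses with the aldehyde of 8 (Knoevenagel, C4a=C8a) and the C2 hydroxyl closes onto C8a. The closest known reaction type is the one-pot asymmetric Maitland–Japp synthesis of tetrahydropyran-4-ones from a 1,3-bis(silyloxy)diene and two aldehydes. Ring B closes by a reversible 6-endo-trig oxa-Michael addition. C2 is set by the catalyst (Si-face addition to acetaldehyde is expected from the (S)-ligand, giving 2R), C3 by the syn preference of BINOL–titanium Mukaiyama aldols through an open transition state whatever the dienol ether geometry (giving 3S, the cis-dimethyl relationship), and C8a by thermodynamic control to the 2,6-cis ring with the bulky group equatorial, a centre that step 9 removes again. The step needs γ- over α-attack of the dienol ether (secured by the silyl dienolate/Lewis acid manifold), reaction at the aldehyde and not the hindered acetyl group of 8, and a second stage free of strong Lewis acid so that 8 does not undergo carbonyl-ene cyclisation onto its isopropenyl group.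

Step 9
Reactants: 15 2,6-cis-tetrahydropyranone ester (enol form)
Product: 17 methyl (2R,3S)-2,3-dimethyl-4-oxo-2,3-dihydro-4H-pyran-5-carboxylate bearing the quaternary side chain at C6, via C4a-selenide 16 (not isolated)
Conditions: NaH, THF, 0 °C; PhSeBr, −78 °C; then H2O2 (30%, excess), pyridine, CH2Cl2, 0 °C → rt
Reagents that add atoms: none
Why: α-Selenenylation of the β-keto ester enolate followed by selenoxide syn-elimination; selenium should enter C4a anti to the bulky C8a substituent, hence syn to the only β-hydrogen (C8a–H), and C2/C3 are safe because the C4a enolate blocks enolisation towards C3.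

Step 10
Reactants: 17 methyl (2R,3S)-2,3-dimethyl-4-oxo-2,3-dihydro-4H-pyran-5-carboxylate bearing the quaternary side chain at C6
Product: 18 (2R,3S,8S)-5-hydroxy-2,3-dimethyl-8-[(2S)-lavandulyl]-8-prenyl-2,3-dihydro-4H-chromene-4,7(8H)-dione
Conditions: LiN(SiMe3)2 (1.1 equiv), THF, −78 → −20 °C, slow addition of base; then AcOH
Reagents that add atoms: none
Why: Dieckmann (intramolecular Claisen) condensation, in which kinetic deprotonation of the acetyl methyl group (C6) and 6-exo-trig attack on the C5 ester close ring A; the released methoxide deprotonates the acidic product, whose anion shields ring B from enolisation at C3.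

Step 11
Reactants: 18 (2R,3S,8S)-5-hydroxy-2,3-dimethyl-8-[(2S)-lavandulyl]-8-prenyl-2,3-dihydro-4H-chromene-4,7(8H)-dione; 19 (E)-cinnamaldehyde
Product: 20 (3S)-3-phenyl-3-(chromenedione-6-yl)propanal (in equilibrium with its lactols, drawn open)
Conditions: (S)-2-[bis(3,5-bis(trifluoromethyl)phenyl)(trimethylsilyloxy)methyl]pyrrolidine (20 mol%), CH2Cl2, 0 °C → rt
Reagents that add atoms: none
Why: Iminium-ion catalysed Michael addition of a cyclic 1,3-dicarbonyl carbon (C6) to an enal; the bulky group of the (S)-catalyst shields one face of the s-trans (E)-iminium ion, so C6 should add to the open face and give the (S)-benzylic centre under catalyst control.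

Step 12
Reactants: 20 (3S)-3-phenyl-3-(chromenedione-6-yl)propanal
Product: 21 target acid CNP0150579.2
Conditions: NaClO2, NaH2PO4, 2-methyl-2-butene (large excess), t-BuOH/H2O, 0 °C
Reagents that add atoms: sodium chlorite [Na+].[O-]Cl=O
Why: Pinnick oxidation of the aldehyde (reacting through the open form of the lactol) under buffered, non-basic conditions with HOCl scavenged, so alkenes and the C3 centre should survive.

**Compound list**

1 | (R)-lavandulol, (2R)-5-methyl-2-(prop-1-en-2-yl)hex-4-en-1-ol | C=C(C)[C@@H](CC=C(C)C)CO | starting material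
2 | (R)-lavandulyl trifluoromethanesulfonate | C=C(C)[C@@H](CC=C(C)C)COS(=O)(=O)C(F)(F)F | intermediate
3 | methyl (S)-3-hydroxybutanoate | C[C@H](O)CC(=O)OC | starting material
4 | methyl (2S,3S)-3-hydroxy-2-[(2S)-5-methyl-2-(prop-1-en-2-yl)hex-4-en-1-yl]butanoate | C[C@H](O)[C@H](C[C@H](CC=C(C)C)C(C)=C)C(=O)OC | intermediate
5 | prenyl bromide, 1-bromo-3-methylbut-2-ene | CC(C)=CCBr | starting material
6 | methyl (2R,3S)-3-hydroxy-2-(3-methylbut-2-en-1-yl)-2-[(2S)-5-methyl-2-(prop-1-en-2-yl)hex-4-en-1-yl]butanoate | C[C@H](O)[C@](C[C@H](CC=C(C)C)C(C)=C)(CC=C(C)C)C(=O)OC | intermediate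
7 | (2S,3S)-2-(3-methylbut-2-en-1-yl)-2-[(2S)-5-methyl-2-(prop-1-en-2-yl)hex-4-en-1-yl]butane-1,3-diol | C[C@H](O)[C@](C[C@H](CC=C(C)C)C(C)=C)(CC=C(C)C)CO | intermediate
8 | (2S)-2-acetyl-5-methyl-2-[(2S)-5-methyl-2-(prop-1-en-2-yl)hex-4-en-1-yl]hex-4-enal | CC(=O)[C@](C[C@H](CC=C(C)C)C(C)=C)(CC=C(C)C)C=O | intermediate
9 | methyl 3-oxopentanoate | CCC(=O)CC(=O)OC | starting material
10 | methyl 3-(trimethylsilyloxy)pent-2-enoate (E/Z mixture, geometry left open because it is lost in step 7) | CCC(O[Si](C)(C)C)=CC(=O)OC | intermediate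
11 | 1-methoxy-1,3-bis(trimethylsilyloxy)penta-1,3-diene (mixture of geometric isomers, used as such) | CC=C(O[Si](C)(C)C)C=C(OC)O[Si](C)(C)C | intermediate
12 | acetaldehyde | CC=O | starting material
13 | methyl (4S,5R)-5-hydroxy-4-methyl-3-oxohexanoate (syn) | O[C@H](C)[C@H](C)C(=O)CC(=O)OC | intermediate
14 | Knoevenagel adduct of 13 and 8 at C4a (E/Z mixture) | O[C@H](C)[C@H](C)C(=O)C(C(=O)OC)=C[C@](CC=C(C)C)(C[C@H](CC=C(C)C)C(C)=C)C(C)=O | intermediate
15 | methyl (2R,3S,6S)-4-hydroxy-2,3-dimethyl-6-[quaternary carbon bearing acetyl, prenyl and (2S)-lavandulyl]-3,6-dihydro-2H-pyran-5-carboxylate (enol form of the 2,6-cis-tetrahydropyran-4-one) | O1[C@H](C)[C@H](C)C(O)=C(C(=O)OC)[C@@H]1[C@](CC=C(C)C)(C[C@H](CC=C(C)C)C(C)=C)C(C)=O | intermediate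
16 | C4a-phenylselenide of 15 (keto form, selenium trans to the C8a side chain) | O1[C@H](C)[C@H](C)C(=O)[C@]([Se]c2ccccc2)(C(=O)OC)[C@@H]1[C@](CC=C(C)C)(C[C@H](CC=C(C)C)C(C)=C)C(C)=O | intermediate
17 | methyl (2R,3S)-2,3-dimethyl-4-oxo-6-[quaternary carbon bearing acetyl, prenyl and (2S)-lavandulyl]-2,3-dihydro-4H-pyran-5-carboxylate | O1[C@H](C)[C@H](C)C(=O)C(C(=O)OC)=C1[C@](CC=C(C)C)(C[C@H](CC=C(C)C)C(C)=C)C(C)=O | intermediate
18 | (2R,3S,8S)-5-hydroxy-2,3-dimethyl-8-(3-methylbut-2-en-1-yl)-8-[(2S)-5-methyl-2-(prop-1-en-2-yl)hex-4-en-1-yl]-2,3-dihydro-4H-chromene-4,7(8H)-dione | C=C(C)[C@@H](CC=C(C)C)C[C@]1(CC=C(C)C)C(=O)C=C(O)C2=C1O[C@H](C)[C@H](C)C2=O | intermediate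
19 | (E)-cinnamaldehyde | O=C/C=C/c1ccccc1 | starting material
20 | (3S)-3-phenyl-3-[(2R,3S,8S)-5-hydroxy-2,3-dimethyl-4,7-dioxo-8-prenyl-8-lavandulyl-3,4,7,8-tetrahydro-2H-chromen-6-yl]propanal | C=C(C)[C@@H](CC=C(C)C)C[C@]1(CC=C(C)C)C(=O)C([C@@H](CC=O)c2ccccc2)=C(O)C2=C1O[C@H](C)[C@H](C)C2=O | intermediate
21 | (3S)-3-phenyl-3-[(2R,3S,8S)-5-hydroxy-2,3-dimethyl-4,7-dioxo-8-prenyl-8-lavandulyl-3,4,7,8-tetrahydro-2H-chromen-6-yl]propanoic acid (CNP0150579.2) | C=C(C)[C@@H](CC=C(C)C)C[C@]1(CC=C(C)C)C(=O)C([C@@H](CC(=O)O)c2ccccc2)=C(O)C2=C1O[C@H](C)[C@H](C)C2=O | target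

**Step count and risks**

Total steps: 12. Longest linear sequence: 10 (steps 1, 2, 3, 4, 5, 8, 9, 10, 11, 12).

Most likely to fail:

1. Step 8. The vinylogous aldol with small, enolisable acetaldehyde may give poor facial or syn selectivity (the facial sense assigned to the (S)-ligand is by analogy and must be confirmed), and the neopentyl-type aldehyde 8 may condense slowly or be lost by amine-induced deformylation. Fallback, known chemistry: setting out from 12, a cinchona-alkaloid/LiClO4-catalysed acyl halide–aldehyde cyclocondensation with propionyl chloride (the O-trimethylsilyl quinine or quinidine catalyst that gives the 3S,4R series) should give cis-(3S,4R)-3,4-dimethyloxetan-2-one F1. Acyl-oxygen opening of the strained lactone with the lithium enolate of methyl acetate gives 13 as an isolated, stereodefined compound. This is condensed with 8 in a separate two-component Knoevenagel/oxa-Michael step and comes back to the route at 15.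

2. Step 2. Elimination or ionisation of the β-branched homoallylic triflate and sluggish C-alkylation of the dianion may dominate. Fallback: setting out from 1, iodination (I2, PPh3, imidazole) gives (R)-lavandulyl iodide F2. The soft potassium enolate of methyl acetoacetate (K2CO3, DMF, 50 °C) is alkylated to methyl 2-[(2S)-lavandulyl]-3-oxobutanoate F3. An (S)-selective ketoreductase reduces the ketone to 4 together with its C2 epimer methyl (2R,3S)-3-hydroxy-2-[(2S)-lavandulyl]butanoate F4. Both epimers are re-enolised at C2 in step 3, so the fallback comes back at 6.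

3. Step 10. Competing deprotonation at C3 would cause epimerisation or retro-oxa-Michael opening of ring B, and aldol closure onto the C4 ketone is also possible. Fallback: setting out from 17, neutral ester cleavage with Me3SnOH (1,2-dichloroethane, 70 °C) gives the carboxylic acid F5. EDC/pentafluorophenol gives the pentafluorophenyl ester F6. Soft enolisation of the methyl ketone with MgBr2·OEt2/iPr2NEt (CH2Cl2, rt) brings about the intramolecular C-acylation without an amide base and comes back at 18.

**Further compounds**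

F1 | step 8 | (3S,4R)-3,4-dimethyloxetan-2-one (cis-β-lactone) | O1[C@H](C)[C@H](C)C1=O
F2 | step 2 | (R)-lavandulyl iodide | C=C(C)[C@@H](CC=C(C)C)CI
F3 | step 2 | methyl 2-[(2S)-lavandulyl]-3-oxobutanoate (C2 epimer mixture) | CC(=O)C(C[C@H](CC=C(C)C)C(C)=C)C(=O)OC
F4 | step 2 | methyl (2R,3S)-3-hydroxy-2-[(2S)-lavandulyl]butanoate (C2 epimer of 4) | C[C@H](O)[C@@H](C[C@H](CC=C(C)C)C(C)=C)C(=O)OC
F5 | step 10 | carboxylic acid from 17 | O1[C@H](C)[C@H](C)C(=O)C(C(=O)O)=C1[C@](CC=C(C)C)(C[C@H](CC=C(C)C)C(C)=C)C(C)=O
F6 | step 10 | pentafluorophenyl ester of F5 | O1[C@H](C)[C@H](C)C(=O)C(C(=O)Oc2c(F)c(F)c(F)c(F)c2F)=C1[C@](CC=C(C)C)(C[C@H](CC=C(C)C)C(C)=C)C(C)=O
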